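One turnover was my unit: a whole charge of starting material passing into product at the pace the closed flask showed, so that the turnovers a vessel gives are that pace times the time spent in it.

| flask | starting material | protic impurity | remark | time |
|---|---|---|---|---|
| violet | 2.8 M | 0.84 M | run made earlier |  |
| teal | 1.4 M | 0.84 M | run made earlier |  |
| ochre | 2.8 M | 1.3 M | run made earlier |  |
| gamma | 2.8 M | 0.840 M | a single well-mixed tank run continuously and read at steady state, 7.50 min in it on average |  |
| eta | 2.8 M | 0.840 M | a tube with plug flow, the mixed feed as stated, residence time 2.5 min | 2.5 min |
| beta | 2.8 M | 0.840 M | everything together in a closed stirred flask, run for 2.5 min | 2.5 min |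
| delta | 2.8 M | 0.840 M | a single well-mixed tank run continuously and read at steady state, 2.5 min in it on average |  |

| run | time / min | product / % | starting material / % |
|---|---|---|---|
| violet | 0.200 | 0 | 23 |
| violet | 0.333 | 4 | 15 |
| violet | 0.500 | 4 | 12 |
| violet | 0.667 | 10 | 10 |
| violet | 1.00 | 16 | 6 |
| violet | 1.50 | 18 | 4 |
| violet | 2.50 | 37 | 3 |
| teal | 0.417 | 6 | 7 |
| teal | 0.833 | 11 | 7 |
| teal | 1.33 | 18 | 6 |
| teal | 1.50 | 23 | 3 |
| teal | 2.00 | 30 | 5 |
| teal | 2.50 | 33 | 5 |
| teal | 3.00 | 38 | 4 |
| ochre | 0.667 | 5 | 8 |
| ochre | 1.33 | 20 | 1 |
| ochre | 2.00 | 27 | 2 |
| ochre | 2.50 | 29 | 2 |
| ochre | 3.00 | 37 | 1 |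

(readings scatter by 2 percentage points)

- the stated concentrations are those of everything mixed, before any reaction; amounts are the same in each set-up
- steps that have been proposed: starting material -> intermediate A; starting material <-> intermediate B; intermediate A <-> intermediate C; intermediate A -> product; starting material <-> dormant form; starting material + protic impurity -> quenched substrate
- the earlier runs were made in a closed, stirred flask

- the set-up with the highest amount of product at the outlet or at the end, in percent of the starting material put in ("none" if the first two lie within 2 percentage points) (gamma / eta / beta / delta / none)
- amount of product at the outlet or at the end, in percent of the starting material put in, gamma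
- amount of product at the outlet or at the end, in percent of the starting material put in, eta
- amount of product at the outlet or at the end, in percent of the starting material put in, beta
- amount of product at the outlet or at the end, in percent of the starting material put in, delta

I divided the last product reading of each earlier run by its time and got 0.148 min⁻¹ for violet, 0.127 min⁻¹ for teal, at [starting material] = 1.4 M, half of violet's, and 0.123 min⁻¹ for ochre, at [protic impurity] = 1.3 M. I carried their mean, 0.133 min⁻¹, as the turnover rate, the share of the charge made into product each minute. Beta and the plug-flow tube eta give every portion the same age, so I reckoned both at 0.332 turnovers, or 33.2% product.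

For the tanks I reckoned two ways. The ages in a mixed tank, its residence-time distribution, are exponential, so averaging the straight line over them returns the turnover count itself: 33.2% for delta and, with 0.995 turnovers, 99.5% for gamma. A balance on a charge taken to drain in proportion to what remains of it, at the turnover rate, gives instead the turnovers divided by one plus the turnovers: 24.9% for delta and 49.9% for gamma. The line cheats at gamma because 67.0% of that outflow is older than the last reading at 3.00 min, against 30.1% for delta. So I committed to the balance for gamma and to the midpoint of the two ways, 29.1%, for delta.

The forecast differed from my reckoning: it named gamma as best, with 45% for gamma, 32% for eta, 32% for beta and 25% for delta, and it said: “Gamma wins simply through its longer residence time.”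

Gamma gave 54.2%, ahead of eta and beta at 34.8% each and delta at 29.8%. Beta left ten times as long, to 25.0 min, held 81.2% product.

    starting material → intermediate A (k = 0.0510 s⁻¹)
    starting material ⇌ intermediate B (K = 1.60, k = 0.0490 s⁻¹)
    intermediate A ⇌ intermediate C (K = 0.620, k = 0.0150 s⁻¹)
    intermediate A → product (k = 0.00950 s⁻¹)
    starting material ⇌ dormant form (K = 1.20, k = 0.0410 s⁻¹)
    starting material + protic impurity → quenched substrate (k = 0.0220 L mol⁻¹ s⁻¹)

The 0.995 turnovers of gamma had given 49.9% by the balance, 4.4 percentage points under its outlet. Applied to beta read at 1.0 min, the turnover rate gives 13.3%, and that flask held 14.0% product.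

The data come from a simulation for substances that don't exist, noise included.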